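**Retrosynthetic overview**
1. Ainsliadimer A (25) ⇒ intramolecular Mukaiyama aldol closes the central cyclopentane (C3–C4′). Its precursor is a C15–C15′-linked bis(silyl enol ether) carrying one 4α-OH, made by Mg/TMSCl reductive β,β-dimerisation of two copies of the masked 3-oxo-4(15)-ene guaianolide 21. Its lactone methylenes are carried as Me2NH adducts.
2. 21 ⇒ Wittig at C10, Mannich masking of the lactone, and β-elimination to the C4=C15 enone. The tricycle comes from an intramolecular Pauson–Khand reaction of a lactone-tethered 1,8-enyne, which forms the seven-membered ring and the cyclopentenone together.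
3. The trans-γ-lactone (C6/C7) ⇐ ketoreductase reduction of an ynone, whose C7 centre comes from a Cu-catalysed asymmetric conjugate addition.
4. Ring order: lactone → seven-membered ring + cyclopentenone (one step) → central cyclopentane.

Assumptions:
- The Weinreb amide is a weaker acceptor than the ethyl ester, so the Grignard adds β to the ester, at C7.
- The C11/C11′ Mannich epimers are carried as mixtures and converge in the last step.
- The 1α-H (cis-fused) epimer is the thermodynamic one at C1.

**Step 1**
Reactants: 1 (mono-ethyl fumarate), 2 (N,O-dimethylhydroxylamine·HCl)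
Product: 3, ethyl (2E)-4-[methoxy(methyl)amino]-4-oxobut-2-enoate
Conditions: EDC·HCl, HOBt, i-Pr2NEt, CH2Cl2, 0 °C → rt
Reagents that add atoms: none
Why: Carbodiimide amide coupling gives the unsymmetrical fumarate acceptor, with the Weinreb amide as the latent C6 carbonyl.

**Step 2**
Reactants: 3; 4 ((3-bromopropoxy)-TBS ether, converted in situ to its Grignard reagent with Mg)
Product: 5, ethyl (3S)-6-(TBSO)-3-[methoxy(methyl)carbamoyl]hexanoate
Conditions: 4, Mg, THF; then CuBr·SMe2 (5 mol%), Josiphos-type ligand (enantiomer giving the 3S adduct), t-BuOMe, –78 °C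
Reagents that add atoms: none (the C8–C10 chain comes from 4)
Why: Cu-catalysed asymmetric 1,4-addition (Feringa-type) to the ester-activated alkene sets C7, the first stereocentre.

**Step 3**
Reactants: 5; 6 (TBDPS propargyl ether)
Product: 7, ethyl (3S)-6-(TBSO)-3-{4-(TBDPSO)but-2-ynoyl}hexanoate
Conditions: 6, n-BuLi, THF, –78 °C; add 5, –78 °C; NH4Cl quench
Reagents that add atoms: none (the alkynyl unit comes from 6)
Why: Weinreb ketone synthesis stops cleanly at the ynone because the chelated tetrahedral intermediate is stable at –78 °C.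

**Step 4**
Reactants: 7
Product: 8, (4S,5S)-4-[3-(TBSO)propyl]-5-[3-(TBDPSO)prop-1-yn-1-yl]oxolan-2-one (trans-γ-lactone)
Conditions: ketoreductase (NADPH-dependent, from a KRED panel), NADP+, glucose/GDH, KPi pH 7, 10% i-PrOH, 30 °C; then PPTS, PhMe, 50 °C
Reagents that add atoms: none
Why: The enzyme reduces the ynone carbonyl with reagent control, with the small alkyne and larger α-branched sp3 side discriminating the faces. A panel hit delivering the 5S alcohol gives the 4,5-trans relationship (6β-H/7α-H), and the γ-hydroxy ester lactonises with loss of EtOH.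

**Step 5**
Reactants: 8
Product: 9, primary alcohol (4S,5S)-4-(3-hydroxypropyl) lactone
Conditions: HF·pyridine, pyridine/THF, 0 °C → rt
Reagents that add atoms: none
Why: The primary alkyl TBS ether is cleaved selectively over the more robust TBDPS ether; the lactone and alkyne are untouched.

**Step 6**
Reactants: 9
Product: 10, 3-[(2S,3S)-2-{3-(TBDPSO)prop-1-yn-1-yl}-5-oxooxolan-3-yl]propanal
Conditions: Dess–Martin periodinane, NaHCO3, CH2Cl2, rt
Reagents that add atoms: none
Why: Mild oxidation gives the aldehyde; the C7 stereocentre is not α to any carbonyl, so it cannot epimerise.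

**Step 7**
Reactants: 10
Product: 11, (4S,5S)-4-(3-hydroxypent-4-en-1-yl)-5-{3-(TBDPSO)prop-1-yn-1-yl}oxolan-2-one (mixture of C10 epimers)
Conditions: vinylMgBr, CeCl3, THF, –78 °C
Reagents that add atoms: vinylmagnesium bromide, C=C[Mg]Br
Why: The organocerium 1,2-adds to the aldehyde without enolising or opening the lactone; the C10 epimers are immaterial because C10 is oxidised to a ketone later.

**Step 8**
Reactants: 11
Product: 12, 10-hydroxy-15-(TBDPSO)-3-oxo-11,13-dihydroguai-4-en-12,6α-olide (6β-H, 7α-H; C1/C10 epimeric mixture)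
Conditions: (i) Co2(CO)8, CH2Cl2, rt; (ii) n-BuSMe, DCE, 83 °C, CO (1 atm)
Reagents that add atoms: carbon monoxide, [C-]#[O+]
Why: The intramolecular Pauson–Khand reaction joins C1–C5 (closing the seven-membered ring with a 5-atom tether) and builds the C2–C3–C4 enone in one step; C1 is only provisional and is equilibrated in step 10.

**Step 9**
Reactants: 12
Product: 13, the 10-oxo analogue (C1 epimeric)
Conditions: Dess–Martin periodinane, NaHCO3, CH2Cl2, rt
Reagents that add atoms: none
Why: The secondary alcohol is oxidised and the C1 stereochemical mixture now sits α to a ketone, so it can be equilibrated.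

**Step 10**
Reactants: 13
Product: 14, 1α-H 10-oxo enone (cis-fusion after reduction; C1 configuration now defined)
Conditions: DBU (0.3 equiv), PhMe, 40 °C
Reagents that add atoms: none
Why: Base-mediated thermodynamic epimerisation through the C10 enolate funnels C1 to the 1α-H epimer.

**Step 11**
Reactants: 14
Product: 15, 10(14)-methylene enone
Conditions: Ph3P=CH2 (from Ph3PCH3Br/KOt-Bu), THF, 0 °C → rt
Reagents that add atoms: methylenetriphenylphosphorane, C=P(c1ccccc1)(c1ccccc1)c1ccccc1
Why: Wittig methylenation is chemoselective for the unhindered cycloheptanone over the conjugated tetrasubstituted enone and the lactone.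

**Step 12**
Reactants: 15
Product: 16, 3-oxo-4,5-dihydro compound (1α-H, 5α-H; C4 epimeric)
Conditions: Stryker's reagent [(Ph3P)CuH]6, PhMe, 0 °C → rt; NH4Cl
Reagents that add atoms: none
Why: Copper-hydride 1,4-reduction delivers H to C5 from the convex α-face, cis to 1α-H, and leaves the exocyclic alkene intact; the TBDPS ether is too poor a leaving group to eliminate from the enolate.

**Step 13**
Reactants: 16
Product: 17, 3-ethylene ketal
Conditions: (TMSOCH2)2, TMSOTf (0.1 equiv), CH2Cl2, –78 → 0 °C
Reagents that add atoms: 1,2-bis(trimethylsilyloxy)ethane, C[Si](C)(C)OCCO[Si](C)(C)C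
Why: Noyori ketalisation protects the only ketone under non-aqueous, mild conditions, so the exocyclic alkene is not disturbed.

**Step 14**
Reactants: 17
Product: 18, 13-(dimethylamino)-11,13-dihydro lactone (C11 epimer mixture)
Conditions: LDA, THF, –78 °C; then Me2N+=CH2 I−, –78 → 0 °C
Reagents that add atoms: Eschenmoser's salt, C=[N+](C)C.[I-]
Why: Enolate aminomethylation gives the Mannich base, a masked α-methylene lactone; C7 is β to the carbonyl and is not scrambled.

**Step 15**
Reactants: 18
Product: 19, 15-alcohol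
Conditions: TBAF, AcOH, THF, 0 °C → rt
Reagents that add atoms: none
Why: Buffered fluoride removes the TBDPS group without E1cB loss of the Mannich amine.

**Step 16**
Reactants: 19
Product: 20, 3-oxo-15-hydroxy Mannich lactone
Conditions: p-TsOH·H2O (1.5 equiv, the excess covers the basic amine), acetone/H2O, 50 °C; NaHCO3 work-up
Reagents that add atoms: none
Why: Acid-catalysed ketal hydrolysis; the lactone and the exocyclic alkene survive these mild conditions.

**Step 17**
Reactants: 20
Product: 21, masked monomer: 13-(dimethylamino)-11,13-dihydro-3-oxoguaia-4(15),10(14)-dien-12,6α-olide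
Conditions: MsCl, Et3N, CH2Cl2, 0 °C; then DBU, rt (use immediately)
Reagents that add atoms: none
Why: Mesylation then E1cB elimination of the β-mesyloxy ketone gives the C4=C15 exocyclic enone regiospecifically, because C15 was installed at C4 by the Pauson–Khand step.

**Step 18**
Reactants: 21 (2 equiv)
Product: 22, C15–C15′-linked dimer as its bis(TMS) enol ether (Δ3(4), Δ3′(4′))
Conditions: Mg (activated), TMSCl, THF/DMF, 0 °C → rt
Reagents that add atoms: chlorotrimethylsilane, C[Si](C)(C)Cl
Why: Mg/TMSCl reductive dimerisation gives the silyloxyallyl radical, which couples at the unhindered C15 termini; no stereocentre is created, and the amine-masked lactone is inert.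

**Step 19**
Reactants: 22
Product: 23, mono-4α-hydroxy-3-ketone / 3′-O-TMS Δ3′(4′) enol ether
Conditions: TBAT (1.0 equiv), THF, –78 °C; O2, –78 °C; then P(OEt)3, –78 °C → rt
Reagents that add atoms: dioxygen, O=O
Why: Fluoride unmasks one enolate statistically; O2 hydroxylation (Gardner-type) occurs on the α-face, since the β-face is shielded by the seven-membered ring, fixing 4α-OH and pushing C15 to β. Unreacted 22 and the bis-hydroxylated by-product are separated and 22 is recycled.

**Step 20**
Reactants: 23
Product: 24, bis-Mannich aldol adduct (3α,4α-diol, spiro C4′, 3′-ketone)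
Conditions: TiCl4, 2,6-di-tert-butylpyridine, CH2Cl2, –78 → –30 °C; aq. NaHCO3
Reagents that add atoms: none
Why: Intramolecular Mukaiyama aldol onto the α-oxygenated, Ti-chelated C3 ketone. The new 5-ring must be cis-fused to the C4–C15 (β) bond, which fixes C3, and attack on the convex α-face of the enol ether sets C4′ with C15′ β.

**Step 21**
Reactants: 24
Product: 25, ainsliadimer A
Conditions: MeI (excess), MeCN, rt; then sat. aq. NaHCO3, CH2Cl2, rt
Reagents that add atoms: none (Me3N is lost)
Why: Quaternisation, then E1cB (Hofmann-type) elimination of both β-ammonium lactones regenerates the two α-methylene lactones and removes the C11/C11′ epimer mixtures.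

**Compound list**
1 | mono-ethyl fumarate | CCOC(=O)/C=C/C(=O)O | starting material
2 | N,O-dimethylhydroxylamine hydrochloride | CNOC.Cl | starting material
3 | ethyl (2E)-4-[methoxy(methyl)amino]-4-oxobut-2-enoate | CCOC(=O)/C=C/C(=O)N(C)OC | intermediate
4 | (3-bromopropoxy)-tert-butyldimethylsilane | CC(C)(C)[Si](C)(C)OCCCBr | starting material
5 | ethyl (3S)-6-(TBSO)-3-[methoxy(methyl)carbamoyl]hexanoate | CCOC(=O)C[C@H](CCCO[Si](C)(C)C(C)(C)C)C(=O)N(C)OC | intermediate
6 | tert-butyldiphenyl(prop-2-yn-1-yloxy)silane | C#CCO[Si](c1ccccc1)(c1ccccc1)C(C)(C)C | starting material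
7 | ynone | CCOC(=O)C[C@H](CCCO[Si](C)(C)C(C)(C)C)C(=O)C#CCO[Si](c1ccccc1)(c1ccccc1)C(C)(C)C | intermediate
8 | (4S,5S) trans-lactone | O=C1C[C@H](CCCO[Si](C)(C)C(C)(C)C)[C@H](O1)C#CCO[Si](c1ccccc1)(c1ccccc1)C(C)(C)C | intermediate
9 | primary alcohol | O=C1C[C@H](CCCO)[C@H](O1)C#CCO[Si](c1ccccc1)(c1ccccc1)C(C)(C)C | intermediate
10 | aldehyde | O=C1C[C@H](CCC=O)[C@H](O1)C#CCO[Si](c1ccccc1)(c1ccccc1)C(C)(C)C | intermediate
11 | allylic alcohol (C10 epimers) | O=C1C[C@H](CCC(O)C=C)[C@H](O1)C#CCO[Si](c1ccccc1)(c1ccccc1)C(C)(C)C | intermediate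
12 | Pauson–Khand tricycle (C1/C10 epimeric) | O=C1C[C@@H]2CCC(O)C3CC(=O)C(CO[Si](c4ccccc4)(c4ccccc4)C(C)(C)C)=C3[C@H]2O1 | intermediate
13 | 10-ketone | O=C1C[C@@H]2CCC(=O)C3CC(=O)C(CO[Si](c4ccccc4)(c4ccccc4)C(C)(C)C)=C3[C@H]2O1 | intermediate
14 | 1α-H 10-ketone | O=C1C[C@@H]2CCC(=O)[C@@H]3CC(=O)C(CO[Si](c4ccccc4)(c4ccccc4)C(C)(C)C)=C3[C@H]2O1 | intermediate
15 | 10-methylene enone | O=C1C[C@@H]2CCC(=C)[C@@H]3CC(=O)C(CO[Si](c4ccccc4)(c4ccccc4)C(C)(C)C)=C3[C@H]2O1 | intermediate
16 | 4,5-dihydro ketone (C4 epimeric) | O=C1C[C@@H]2CCC(=C)[C@@H]3CC(=O)C(CO[Si](c4ccccc4)(c4ccccc4)C(C)(C)C)[C@@H]3[C@H]2O1 | intermediate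
17 | ethylene ketal | O=C1C[C@@H]2CCC(=C)[C@@H]3CC4(OCCO4)C(CO[Si](c5ccccc5)(c5ccccc5)C(C)(C)C)[C@@H]3[C@H]2O1 | intermediate
18 | Mannich lactone ketal | O=C1C(CN(C)C)[C@@H]2CCC(=C)[C@@H]3CC4(OCCO4)C(CO[Si](c5ccccc5)(c5ccccc5)C(C)(C)C)[C@@H]3[C@H]2O1 | intermediate
19 | 15-alcohol ketal | O=C1C(CN(C)C)[C@@H]2CCC(=C)[C@@H]3CC4(OCCO4)C(CO)[C@@H]3[C@H]2O1 | intermediate
20 | 15-hydroxy ketone | O=C1C(CN(C)C)[C@@H]2CCC(=C)[C@@H]3CC(=O)C(CO)[C@@H]3[C@H]2O1 | intermediate
21 | masked monomer enone | O=C1C(CN(C)C)[C@@H]2CCC(=C)[C@@H]3CC(=O)C(=C)[C@@H]3[C@H]2O1 | intermediate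
22 | bis(TMS enol ether) dimer | O=C1C(CN(C)C)[C@@H]2CCC(=C)[C@@H]3CC(O[Si](C)(C)C)=C(CCC4=C(O[Si](C)(C)C)C[C@H]5C(=C)CC[C@H]6C(CN(C)C)C(=O)O[C@@H]6[C@@H]45)[C@@H]3[C@H]2O1 | intermediate
23 | 4α-hydroxy ketone / enol ether | O=C1C(CN(C)C)[C@@H]2CCC(=C)[C@@H]3CC(=O)[C@](O)(CCC4=C(O[Si](C)(C)C)C[C@H]5C(=C)CC[C@H]6C(CN(C)C)C(=O)O[C@@H]6[C@@H]45)[C@@H]3[C@H]2O1 | intermediate
24 | bis-Mannich aldol adduct | CN(C)CC1C(=O)O[C@@H]2[C@@H]3[C@@H](C[C@@]4(O)[C@]3(O)CC[C@]43C(=O)C[C@H]4C(=C)CC[C@H]5C(CN(C)C)C(=O)O[C@@H]5[C@H]43)C(=C)CC[C@@H]12 | intermediate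
25 | ainsliadimer A | C=C1C(=O)O[C@@H]2[C@@H]3[C@@H](C[C@@]4(O)[C@]3(O)CC[C@]43C(=O)C[C@H]4C(=C)CC[C@H]5C(=C)C(=O)O[C@@H]5[C@H]43)C(=C)CC[C@@H]12 | target

**Totals**
- Total steps: 21.
- Longest linear sequence: 21 steps (1 → 3 → 5 → … → 25). Compound 21 is made once and used twice in step 18.

**Three steps most likely to fail**
1. **Step 8 (Pauson–Khand, 1,8-enyne).** Seven-membered ring closure may be low-yielding, and the C1 diastereoselectivity is uncertain.
   - Fallback (changes approach): close the cycloheptene by RCM of the divinyl lactone derived from 10, then build the cyclopentanone by Pd-TMM [3+2] cycloaddition and ozonolysis. Install C15 as a hydroxymethyl group by aldol with formaldehyde.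
2. **Step 18 (with the statistical desymmetrisation in step 19).** Reductive β,β-dimerisation may be inefficient, and mono-hydroxylation gives at most about 50%.
   - Fallback (changes approach): replace the radical–radical coupling with a stepwise Giese-type photoredox coupling. Add the C15 radical from a redox-active ester of a ketal-protected 4α-hydroxy half to enone 21, then remove the ketal and close the ring by intramolecular aldol.
3. **Step 20 (spiro aldol).** The hindered quaternary–quaternary bond may form slowly, the Lewis acid may isomerise the exocyclic alkenes, or the wrong C4′ epimer may form.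
   - Fallback (changes approach): protodesilylate 23 to the 1,6-diketone and close the ring by pyrrolidine/AcOH enamine aldol. This proceeds by reversible retro-aldol/aldol and drives toward the thermodynamic spiro epimer.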